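## The problem

The target **18** has no stereocentres, so nothing has to be set or relayed and the whole difficulty is regiochemical. Ring A is a pentasubstituted phenol with OH at C1, the 2,4-dibromophenoxy group at C2, Br at C3, Cl at C4, Br at C5 and a single hydrogen at C6; ring B is joined to it only through the ether oxygen. That hydrogen sits on the carbon ortho to the hydroxyl, the most nucleophilic carbon of the ring, whereas both ring A bromines are meta to the hydroxyl and ortho and para only to the ether oxygen, a weak director shared with ring B, whose free ortho carbon C6' competes for electrophilic bromine. The three halogens on C3, C4 and C5 therefore cannot be laid down by successive halogenation of a simple phenol without an additional control element. The four aryl C–Br bonds rule out palladium- or copper-mediated ether formation, alkyllithium reagents and hydrogenolysis, and the ring B hydrogen between the two bromines is acidic towards amide bases. The enabling feature is that C1 (OH) and C2 (OAr) are adjacent and C4 (Cl) is para to C1. C6, C1 and C2 can therefore come from C2, C3 and C4 of a 4-aryloxyacetoacetate, and C3, C4 and C5 from the three carbons of 2-chloromalonaldehyde. The ester carbon then ends up on C6, the one carbon that must finish as C–H, and provides a handle there.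

## Retrosynthesis

**18 from 16.** The C6–H bond is traced back to a C6–NH2 bond, removed through diazonium salt **17**. A nitrogen on C6 is ortho to C5 and para to C3, the two carbons that need bromine, and it is removable. The forward step is diazotisation of a hindered, weakly basic ortho-aminophenol and reduction with H3PO2.

**16 from 15, 15 from 13.** The two ring A C–Br bonds are cut. The aminophenol is kept masked as benzoxazolone **13** during bromination, which proceeds through monobromide **14** to **15**; the mask keeps the donor nitrogen but prevents oxidation to a quinone imine. The neighbouring option, brominating salicylate **9** directly and then removing the carboxyl, is two steps shorter but was rejected. In **9**, C3 and C5 are para and ortho to the ester and meta to the hydroxyl, so after the first bromine the second substitution should be slower than attack at C6' of ring B. With nitrogen in place of the carboxyl carbon, each site is activated by both the nitrogen and the ether oxygen, and ring B is left behind.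

**13 from 10, 10 from 9.** The C6–N bond is traced to the C6–CO2H bond by a Curtius rearrangement through acyl azide **11** and isocyanate **12**, which the neighbouring hydroxyl traps. The carboxyl left by the ring construction thus becomes the director rather than a passive blocking group. Acid **10** comes from ester **9** by saponification.

**9 from 5 and 7 (key disconnection).** The C2–C3 and C5–C6 bonds of ring A are cut, giving the 4-aryloxy-1,3-bis(silyloxy)diene **5** and silylated 2-chloromalonaldehyde **7**. Against late halogenation of a preformed arene, this fixes OH, OAr and Cl in their final relationship from open-chain precursors and leaves only the two future C–Br carbons and the carboxyl-bearing carbon to be dealt with. The dielectrophile is symmetric, so there is no orientation problem. The forward reaction must form two C–C bonds and aromatise without touching the C–Br bonds.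

**5 from 4, 4 from 3, 3 from 1 and 2; 7 from 6.** The silyl groups are removed in two stages back to keto ester **3**. The diaryl ether oxygen is attached in **3** by displacement of chloride from methyl 4-chloroacetoacetate **2** by 2,4-dibromophenol **1**. This is an SN2 reaction at a saturated carbon, needs no metal, and brings in both ring B bromines in their final positions. Enal **7** is the O-silyl derivative of commercial 2-chloromalonaldehyde **6**.

## Roads not taken

**Alternative 1:** Ring B is built last. Its C1'–C2' and C5'–C6' bonds are cut, leading to the ethynyl ether of a finished ring A, 1,3-dibromo-2-chloro-4-(ethynyloxy)-5-methoxybenzene A1, and to 3,5-dibromo-2H-pyran-2-one A2.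
- Forward key step: cycloaddition of A1 across C3 and C6 of A2 with loss of CO2 gives 1,3-dibromo-2-chloro-4-(2,4-dibromophenoxy)-5-methoxybenzene A3; O-demethylation of A3 would finish.
- Merits: both ring B bromines are placed by the polarity of the cycloaddition, with no electrophilic bromination of ring B.
- Weak points: A1 already contains the whole pentasubstituted ring A, so the hard part is untouched. Aryl ethynyl ethers are normally made by elimination with alkyllithium, which the aryl bromides of A1 would not tolerate. They are also thermally fragile, while alkyne additions to bromopyrones such as A2 need heat. A deprotection is added.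
- Comparison: its only advantage, a regiochemically certain ring B, is obtained in the chosen plan by starting from **1**.

**Alternative 2:** The two ring A C–Br bonds are cut with an amino group on the future chlorine carbon.
- Forward key step: 3-(2,4-dibromophenoxy)-4-methoxyaniline A4 takes two bromines ortho to nitrogen to give 2,6-dibromo-3-(2,4-dibromophenoxy)-4-methoxyaniline A5. A Sandmeyer reaction of A5 with CuCl then gives A3, and demethylation gives **18**.
- Merits: the amino group overrides every other director, ring B cannot compete, and the same nitrogen becomes the chlorine. The sequence from A4 through A5 is short.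
- Weak points: in A4 the ether oxygen is meta to nitrogen, so the diaryl ether cannot be made by nucleophilic aromatic substitution. It needs a copper-mediated coupling in the presence of aryl bromides, or a diaryliodonium reagent. A Sandmeyer reaction on the tetrabromide A5 and a BBr3 demethylation follow.
- Comparison: this road is probably two or three steps shorter, and its bromination is as secure as the one adopted here, which uses the same principle of a nitrogen that directs and is then removed. The chosen plan offers in return an ether bond made by plain alkylation, a chlorine that arrives in a building block, and no methyl ether to cleave.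

**Alternative 3:** The two ring B C–Br bonds are cut.
- Forward key step: 3,5-dibromo-4-chloro-2-phenoxyphenyl acetate A6 is brominated para and then ortho to the ether oxygen to give 3,5-dibromo-4-chloro-2-(2,4-dibromophenoxy)phenyl acetate A7; acetate cleavage of A7 would finish.
- Merits: the innate selectivity of a phenoxy ring is used, ring A is deactivated by the acetate and three halogens, and the last steps are trivial.
- Weak points: A6 presupposes the complete ring A with both bromines meta to oxygen, which is the actual problem. The reaction must also stop at A7, before a third bromine enters at C6', and the ring A hydrogen ortho to the acyloxy group is not fully protected.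
- Comparison: the endgame is as simple as that of the chosen plan, but nothing is offered for ring A, and the chosen plan makes the ring B bromination unnecessary.

Key step: step 5

Assumption: silyl enol ethers **4**, **5** and **7** form as mixtures of double-bond isomers and are used as such; this geometry is lost on aromatisation and is left unspecified.

## Route

Step 1
Reactants: 1 2,4-dibromophenol; 2 methyl 4-chloro-3-oxobutanoate (methyl 4-chloroacetoacetate)
Product: 3 methyl 4-(2,4-dibromophenoxy)-3-oxobutanoate
Conditions: NaH (2.1 equiv), THF, 0 °C to reflux; aq. HCl work-up
Reagents that add atoms: none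
Why: Williamson-type SN2 displacement of an activated alpha-chloroketone chloride by the phenoxide; the second equivalent of NaH holds the keto ester as its enolate and suppresses self-condensation, and no metal catalyst touches the aryl bromides.

Step 2
Reactants: 3 methyl 4-(2,4-dibromophenoxy)-3-oxobutanoate
Product: 4 methyl 4-(2,4-dibromophenoxy)-3-(trimethylsilyloxy)but-2-enoate
Conditions: Me3SiCl, NEt3, toluene, 20 °C
Reagents that add atoms: chlorotrimethylsilane, C[Si](C)(C)Cl
Why: Amine-mediated O-silylation of a beta-keto ester gives the conjugated 3-silyloxy enoate, the standard first stage of a 1,3-bis(silyloxy)diene preparation.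

Step 3
Reactants: 4 methyl 4-(2,4-dibromophenoxy)-3-(trimethylsilyloxy)but-2-enoate
Product: 5 4-(2,4-dibromophenoxy)-1-methoxy-1,3-bis(trimethylsilyloxy)buta-1,3-diene
Conditions: LiN(i-Pr)2 (1.1 equiv), THF, −78 °C; then Me3SiCl, −78 to 20 °C
Reagents that add atoms: chlorotrimethylsilane, C[Si](C)(C)Cl
Why: Gamma-deprotonation of the vinylogous ester and O-silylation of the dienolate at the ester oxygen is the standard second stage; the methylene is acidified by conjugation and by the aryloxy group, so it should be removed faster than the ring B hydrogen between the bromines if the base is not in excess.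

Step 4
Reactants: 6 2-chloromalonaldehyde
Product: 7 2-chloro-3-(trimethylsilyloxy)prop-2-enal
Conditions: Me3SiCl, NEt3, Et2O, 0 to 20 °C; filtered and used crude
Reagents that add atoms: chlorotrimethylsilane, C[Si](C)(C)Cl
Why: O-silylation of the enol form of a 1,3-dicarbonyl compound, as used to make 3-silyloxy-2-en-1-ones from 1,3-diketones; the product is moisture-sensitive and is used directly.

Step 5
Reactants: 5 4-(2,4-dibromophenoxy)-1-methoxy-1,3-bis(trimethylsilyloxy)buta-1,3-diene; 7 2-chloro-3-(trimethylsilyloxy)prop-2-enal
Product: 9 methyl 5-chloro-3-(2,4-dibromophenoxy)-2-hydroxybenzoate, via open-chain chloroenal keto ester 8 (not isolated)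
Conditions: TiCl4 (1.1 equiv), CH2Cl2, −78 to 20 °C; aq. HCl work-up
Reagents that add atoms: none
Why: TiCl4 activates the carbonyl of 7, and the aryloxy-bearing terminal carbon of diene 5, its most nucleophilic site, adds in a Mukaiyama-type aldol step; loss of silanol then unmasks the second aldehyde as chloroenal 8, held as its silyl or titanium enolate on the ester side. The central carbon of the former diene attacks that aldehyde intramolecularly, closing ring A in a 6-exo-trig (enolexo) aldol cyclisation, and dehydration with tautomerisation aromatises. The closest known reaction type is the TiCl4-mediated formal (3+3) cyclocondensation of 1,3-bis(silyloxy)-1,3-butadienes with 3-silyloxy-2-en-1-ones to salicylates, including 2-chloro electrophiles and 4-aryloxy dienes. The two new bonds are C2–C3 and C5–C6 of ring A. No stereocentre survives: the one in 8 and the enal geometry, which can equilibrate under the Lewis acid, are erased on aromatisation. The step needs regiocontrol in principle, but the dielectrophile is symmetric, so either aldehyde carbon and either order of bond formation gives the same salicylate. Chemoselectivity rests on the inertness of aryl C–Br and C–O bonds to TiCl4 at these temperatures.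

Step 6
Reactants: 9 methyl 5-chloro-3-(2,4-dibromophenoxy)-2-hydroxybenzoate
Product: 10 5-chloro-3-(2,4-dibromophenoxy)-2-hydroxybenzoic acid
Conditions: NaOH (aq, 2 M), MeOH/THF, 60 °C; then aq. HCl
Reagents that add atoms: sodium hydroxide (aqueous), [Na+].[OH-]
Why: Ordinary saponification of a methyl salicylate; the unactivated aryl halides and the diaryl ether are inert to aqueous hydroxide at this temperature.

Step 7
Reactants: 10 5-chloro-3-(2,4-dibromophenoxy)-2-hydroxybenzoic acid
Product: 13 5-chloro-7-(2,4-dibromophenoxy)-1,3-benzoxazol-2(3H)-one, via acyl azide 11 (not isolated), via isocyanate 12 (not isolated)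
Conditions: (PhO)2P(O)N3, NEt3, toluene, 20 to 100 °C
Reagents that add atoms: diphenylphosphoryl azide, [N-]=[N+]=NP(=O)(Oc1ccccc1)Oc1ccccc1
Why: Curtius rearrangement of the acyl azide with loss of N2, followed by addition of the ortho hydroxyl to the isocyanate, is the established conversion of salicylic acids into benzoxazolones; it puts nitrogen on C6 of ring A and masks both heteroatoms.

Step 8
Reactants: 13 5-chloro-7-(2,4-dibromophenoxy)-1,3-benzoxazol-2(3H)-one
Product: 15 4,6-dibromo-5-chloro-7-(2,4-dibromophenoxy)-1,3-benzoxazol-2(3H)-one, via 6-bromo monobromide 14 (not isolated)
Conditions: Br2 (2.4 equiv), NaOAc, AcOH, 20 to 60 °C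
Reagents that add atoms: bromine, BrBr
Why: Electrophilic aromatic bromination directed by the ring nitrogen, first para to it (as 5-chlorobenzoxazolone brominates at C6) and then ortho; each site is also ortho or para to the ether oxygen, whereas C6' of ring B has only the shared oxygen and two meta bromines. The carbamate mask prevents oxidation to a quinone imine.

Step 9
Reactants: 15 4,6-dibromo-5-chloro-7-(2,4-dibromophenoxy)-1,3-benzoxazol-2(3H)-one
Product: 16 2-amino-3,5-dibromo-4-chloro-6-(2,4-dibromophenoxy)phenol
Conditions: NaOH (aq, 4 M), EtOH, reflux, N2; then AcOH to pH 6
Reagents that add atoms: none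
Why: Alkaline hydrolysis of the cyclic carbamate with loss of carbonate is the standard release of 2-aminophenols from benzoxazolones; the electron-rich ring after opening is not prone to nucleophilic displacement of halide.

Step 10
Reactants: 16 2-amino-3,5-dibromo-4-chloro-6-(2,4-dibromophenoxy)phenol
Product: 18 3,5-dibromo-4-chloro-2-(2,4-dibromophenoxy)phenol, via arenediazonium hydrogensulfate 17 (not isolated)
Conditions: NaNO2, conc. H2SO4/AcOH, 0–5 °C; then H3PO2 (50% aq), 0 to 20 °C
Reagents that add atoms: none
Why: Diazotisation with nitrosylsulfuric acid suits a hindered, weakly basic aniline, and hydrodediazoniation with H3PO2 (radical chain, hydrogen from P–H) is the classical deamination of 2,6-disubstituted anilines such as 2,4,6-tribromoaniline. Sulfuric rather than hydrochloric acid avoids chloride exchange at carbons activated by the diazonium group, and the strong acid keeps the ortho hydroxyl protonated.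

## Compound list

1 | 2,4-dibromophenol | Oc1ccc(Br)cc1Br | starting material
2 | methyl 4-chloro-3-oxobutanoate (methyl 4-chloroacetoacetate) | COC(=O)CC(=O)CCl | starting material
3 | methyl 4-(2,4-dibromophenoxy)-3-oxobutanoate | COC(=O)CC(=O)COc1ccc(Br)cc1Br | intermediate
4 | methyl 4-(2,4-dibromophenoxy)-3-(trimethylsilyloxy)but-2-enoate (double-bond isomer mixture) | COC(=O)C=C(O[Si](C)(C)C)COc1ccc(Br)cc1Br | intermediate
5 | 4-(2,4-dibromophenoxy)-1-methoxy-1,3-bis(trimethylsilyloxy)buta-1,3-diene (double-bond isomer mixture) | COC(O[Si](C)(C)C)=CC(O[Si](C)(C)C)=COc1ccc(Br)cc1Br | intermediate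
6 | 2-chloromalonaldehyde (2-chloropropanedial) | O=CC(Cl)C=O | starting material
7 | 2-chloro-3-(trimethylsilyloxy)prop-2-enal (double-bond isomer mixture) | O=CC(Cl)=CO[Si](C)(C)C | intermediate
8 | methyl (E)-6-chloro-4-(2,4-dibromophenoxy)-3,7-dioxohept-5-enoate (racemic at C4; present as its silyl or titanium enolate) | COC(=O)CC(=O)C(Oc1ccc(Br)cc1Br)/C=C(\C=O)Cl | intermediate (not isolated)
9 | methyl 5-chloro-3-(2,4-dibromophenoxy)-2-hydroxybenzoate | COC(=O)c1cc(Cl)cc(Oc2ccc(Br)cc2Br)c1O | intermediate
10 | 5-chloro-3-(2,4-dibromophenoxy)-2-hydroxybenzoic acid | OC(=O)c1cc(Cl)cc(Oc2ccc(Br)cc2Br)c1O | intermediate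
11 | 5-chloro-3-(2,4-dibromophenoxy)-2-hydroxybenzoyl azide | [N-]=[N+]=NC(=O)c1cc(Cl)cc(Oc2ccc(Br)cc2Br)c1O | intermediate (not isolated)
12 | 4-chloro-2-(2,4-dibromophenoxy)-6-isocyanatophenol | O=C=Nc1cc(Cl)cc(Oc2ccc(Br)cc2Br)c1O | intermediate (not isolated)
13 | 5-chloro-7-(2,4-dibromophenoxy)-1,3-benzoxazol-2(3H)-one | O=C1Nc2cc(Cl)cc(Oc3ccc(Br)cc3Br)c2O1 | intermediate
14 | 6-bromo-5-chloro-7-(2,4-dibromophenoxy)-1,3-benzoxazol-2(3H)-one | O=C1Nc2cc(Cl)c(Br)c(Oc3ccc(Br)cc3Br)c2O1 | intermediate (not isolated)
15 | 4,6-dibromo-5-chloro-7-(2,4-dibromophenoxy)-1,3-benzoxazol-2(3H)-one | O=C1Nc2c(Br)c(Cl)c(Br)c(Oc3ccc(Br)cc3Br)c2O1 | intermediate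
16 | 2-amino-3,5-dibromo-4-chloro-6-(2,4-dibromophenoxy)phenol | Nc1c(Br)c(Cl)c(Br)c(Oc2ccc(Br)cc2Br)c1O | intermediate
17 | 4,6-dibromo-5-chloro-3-(2,4-dibromophenoxy)-2-hydroxybenzenediazonium hydrogensulfate | N#[N+]c1c(O)c(Oc2ccc(Br)cc2Br)c(Br)c(Cl)c1Br.OS(=O)(=O)[O-] | intermediate (not isolated)
18 | 3,5-dibromo-4-chloro-2-(2,4-dibromophenoxy)phenol | Oc1cc(Br)c(Cl)c(Br)c1Oc1ccc(Br)cc1Br | target

## Step count and risk

Total steps: 10. Longest linear sequence: 9 steps (steps 1–3 and 5–10); step 4 is a one-step side branch.

**Step 5 (key step).** The most likely failure is hydrolysis or oligomerisation of the sensitive silyloxy enal 7 under the Lewis acid, together with protodesilylation of diene 5 back to the keto ester, so that cyclisation does not keep pace with decomposition. Fallback: the ring can be closed anionically, setting out from keto ester 3 and dialdehyde 6. The two are condensed with piperidinium acetate in ethanol: a Knoevenagel condensation at the doubly activated methylene of 3 is followed by intramolecular aldol condensation of the aryloxy-bearing methylene and dehydration, the classical malonaldehyde–ketone phenol synthesis. The same two C–C bonds form and the route is rejoined at 9. No compound outside the list is involved, so the entry for this fallback is F0. This fallback also covers a failure of step 4.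

**Step 3.** LiN(i-Pr)2 may competitively deprotonate ring B between its two bromines, followed by silylation or halogen migration, and the diene may be lost by hydrolysis on handling. Fallback: setting out from 3, both silyl groups are introduced in one operation by soft enolisation with Me3SiOTf (2.2 equiv) and NEt3 in Et2O at 0 °C, which avoids any strong base. The route is rejoined at 5. No compound outside the list is involved, so the entry for this fallback is F0.

**Step 8.** The second bromination, at the carbon ortho to nitrogen and flanked by chlorine, may stall at 14. Forcing it would erode the preference for ring A over C6' of ring B. Fallback: setting out from 13, the mask is removed first with aqueous NaOH to give 2-amino-4-chloro-6-(2,4-dibromophenoxy)phenol F1. The much more activated free aniline is then brominated at low temperature with N-bromosuccinimide (2 equiv) in MeCN, rejoining at 16. The reagent is kept stoichiometric and cold to limit oxidation of the aminophenol.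

**Step 10.** The ortho-hydroxy diazonium ion may collapse to a diazo-oxide (quinone diazide) that resists reduction, or may couple with unreacted aminophenol. Fallback: setting out from 16, the phenol is first blocked by selective O-sulfonylation of the phenoxide (TsCl, K2CO3, acetone) to give 2-amino-3,5-dibromo-4-chloro-6-(2,4-dibromophenoxy)phenyl 4-methylbenzenesulfonate F2. Diazotisation as in step 10 then gives 4,6-dibromo-5-chloro-3-(2,4-dibromophenoxy)-2-(tosyloxy)benzenediazonium hydrogensulfate F3, an ordinary 2,6-disubstituted arenediazonium salt. H3PO2 reduces it to 3,5-dibromo-4-chloro-2-(2,4-dibromophenoxy)phenyl 4-methylbenzenesulfonate F4. Cleavage of the sulfonate with NaOH in MeOH/THF rejoins the route at 18.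

## Further compounds

F0 | step 5 | none | none
F0 | step 3 | none | none
F1 | step 8 | 2-amino-4-chloro-6-(2,4-dibromophenoxy)phenol | Nc1cc(Cl)cc(Oc2ccc(Br)cc2Br)c1O
F2 | step 10 | 2-amino-3,5-dibromo-4-chloro-6-(2,4-dibromophenoxy)phenyl 4-methylbenzenesulfonate | Cc1ccc(cc1)S(=O)(=O)Oc1c(N)c(Br)c(Cl)c(Br)c1Oc1ccc(Br)cc1Br
F3 | step 10 | 4,6-dibromo-5-chloro-3-(2,4-dibromophenoxy)-2-(tosyloxy)benzenediazonium hydrogensulfate | Cc1ccc(cc1)S(=O)(=O)Oc1c([N+]#N)c(Br)c(Cl)c(Br)c1Oc1ccc(Br)cc1Br.OS(=O)(=O)[O-]
F4 | step 10 | 3,5-dibromo-4-chloro-2-(2,4-dibromophenoxy)phenyl 4-methylbenzenesulfonate | Cc1ccc(cc1)S(=O)(=O)Oc1cc(Br)c(Cl)c(Br)c1Oc1ccc(Br)cc1Br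
A1 | alternative 1 | 1,3-dibromo-2-chloro-4-(ethynyloxy)-5-methoxybenzene | COc1cc(Br)c(Cl)c(Br)c1OC#C
A2 | alternative 1 | 3,5-dibromo-2H-pyran-2-one | O=C1OC=C(Br)C=C1Br
A3 | alternative 1 | 1,3-dibromo-2-chloro-4-(2,4-dibromophenoxy)-5-methoxybenzene | COc1cc(Br)c(Cl)c(Br)c1Oc1ccc(Br)cc1Br
A4 | alternative 2 | 3-(2,4-dibromophenoxy)-4-methoxyaniline | COc1ccc(N)cc1Oc1ccc(Br)cc1Br
A5 | alternative 2 | 2,6-dibromo-3-(2,4-dibromophenoxy)-4-methoxyaniline | COc1cc(Br)c(N)c(Br)c1Oc1ccc(Br)cc1Br
A6 | alternative 3 | 3,5-dibromo-4-chloro-2-phenoxyphenyl acetate | CC(=O)Oc1cc(Br)c(Cl)c(Br)c1Oc1ccccc1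
A7 | alternative 3 | 3,5-dibromo-4-chloro-2-(2,4-dibromophenoxy)phenyl acetate | CC(=O)Oc1cc(Br)c(Cl)c(Br)c1Oc1ccc(Br)cc1Br
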